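**Strategy.** The route rests on cutting the bond between C1′ of ring A and the ketone carbon. Ring A carries oxygens at C2′ and C4′, the prenyl group at C3′ between them and the acyl group at C1′. This is the substitution pattern of a 2-alkyl-4-acylcyclohexane-1,3-dione, and the key step exploits it by building ring A as a cyclohexenone. The C6 lithium enolate of 3-allyloxy-2-prenylcyclohex-2-en-1-one is acylated by the N-methoxy-N-methylamide of tris-silylated (R)-danshensu. This forms the C1′–C(=O) bond regiospecifically and brings in the only stereocentre from the chiral pool. Dehydrogenation, deallylation and desilylation then give the target.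

Key step: step 6

Remark on ring size: the vinylogous ester partner of the key step must be the six-membered cyclohex-2-enone with three ring CH2 groups, since only that ring maps onto the six carbons of ring A; it is drawn so below.

Remark on the acid: (R)-danshensu is taken as the free acid; it is handled under argon because of the catechol.

Remark on stereochemistry: C6 of the acylated cyclohexenone and the hemiaminal carbon of its lithium precursor form without control; both centres disappear later.

**Step 1**
Reactants: 1 cyclohexane-1,3-dione; 2 prenyl bromide (1-bromo-3-methylbut-2-ene)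
Product: 3 2-(3-methylbut-2-en-1-yl)cyclohexane-1,3-dione
Conditions: KOH (1.05 equiv), H2O, 0 °C to rt
Reagents that add atoms: none
Why: In water the fully ionised dione is hydrogen-bonded at oxygen, so the soft allylic bromide should be taken up mainly at C2 (C-alkylation of a 1,3-dicarbonyl enolate, an SN2 reaction at the primary allylic carbon), and the neutral O-prenyl ether and 2,2-diprenyl dione that form beside it are removed by base extraction of the acidic product.

**Step 2**
Reactants: 3 2-(3-methylbut-2-en-1-yl)cyclohexane-1,3-dione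
Product: 4 3-(allyloxy)-2-(3-methylbut-2-en-1-yl)cyclohex-2-en-1-one
Conditions: allyl alcohol, PPh3, DIAD, THF, 0 °C to rt
Reagents that add atoms: allyl alcohol, C=CCO
Why: Mitsunobu etherification, in which the acidic enol of 3 protonates the PPh3–DIAD betaine and its oxygen displaces the allyloxyphosphonium ion, should give the vinylogous ester under neutral conditions, without the acid that would cyclise the prenyl group onto the enol oxygen and without the C-allylation that allyl halides and base tend to give.

**Step 3**
Reactants: 5 (R)-danshensu, (R)-3-(3,4-dihydroxyphenyl)-2-hydroxypropanoic acid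
Product: 6 methyl (R)-3-(3,4-dihydroxyphenyl)-2-hydroxypropanoate
Conditions: MeOH, H2SO4 (cat.), reflux, Ar
Reagents that add atoms: methanol, CO
Why: Fischer esterification of the carboxylic acid in a large excess of methanol, under acidic conditions that do not enolise the carbinol centre.

**Step 4**
Reactants: 6 methyl (R)-3-(3,4-dihydroxyphenyl)-2-hydroxypropanoate
Product: 7 methyl (R)-2-(tert-butyldimethylsilyloxy)-3-[3,4-bis(tert-butyldimethylsilyloxy)phenyl]propanoate
Conditions: TBSCl (3.6 equiv), imidazole (7 equiv), DMF, rt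
Reagents that add atoms: tert-butyldimethylsilyl chloride, CC(C)(C)[Si](C)(C)Cl
Why: Silyl ether formation at the two phenols and the secondary alcohol with the imidazole-activated silyl chloride, which does not touch the stereocentre.

**Step 5**
Reactants: 7 methyl (R)-2-(tert-butyldimethylsilyloxy)-3-[3,4-bis(tert-butyldimethylsilyloxy)phenyl]propanoate
Product: 8 (R)-2-(tert-butyldimethylsilyloxy)-3-[3,4-bis(tert-butyldimethylsilyloxy)phenyl]-N-methoxy-N-methylpropanamide
Conditions: MeNH(OMe)·HCl (1.6 equiv), iPrMgCl (3.2 equiv), THF, −20 to 0 °C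
Reagents that add atoms: N,O-dimethylhydroxylamine hydrochloride, CNOC.Cl
Why: Weinreb amide formation from an ester by aminolysis with the chloromagnesium amide made in the flask, a weakly basic nucleophile that adds at low temperature without enolising the α-silyloxy ester or attacking the aryl silyl ethers.

**Step 6**
Reactants: 4 3-(allyloxy)-2-(3-methylbut-2-en-1-yl)cyclohex-2-en-1-one; 8 (R)-2-(tert-butyldimethylsilyloxy)-3-[3,4-bis(tert-butyldimethylsilyloxy)phenyl]-N-methoxy-N-methylpropanamide
Product: 11 3-(allyloxy)-6-{(2R)-2-(tert-butyldimethylsilyloxy)-3-[3,4-bis(tert-butyldimethylsilyloxy)phenyl]propanoyl}-2-(3-methylbut-2-en-1-yl)cyclohex-2-en-1-one, via lithium dienolate 9 (not isolated), via lithium hemiaminal chelate 10 (not isolated)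
Conditions: LiN(iPr)2 (2.0 equiv), THF, −78 °C, 4 (2.05 equiv) added to the base; then 8 (1.0 equiv), −78 to −40 °C; AcOH, −78 °C
Reagents that add atoms: none
Why: LiN(iPr)2 removes the C6 proton of vinylogous ester 4 under kinetic control to give the cross-conjugated lithium dienolate 9, whose C6 carbon adds to the amide carbonyl of 8 to give the lithium-chelated N-methoxy-N-methyl hemiaminal 10, and this releases ketone 11 only on the acetic acid quench. The closest known reaction type is the acylation of lithium ketone and ester enolates by N-methoxy-N-methylamides (Weinreb ketone synthesis with an enolate as nucleophile), applied to the α′-enolate of a 3-alkoxycyclohex-2-enone, a standard nucleophile for alkylation and acylation. No ring is closed and no lasting stereocentre is made, because C6 of 11 is an enolisable β-diketone carbon that becomes aromatic C1′ in step 7. Attack through C6 and not through the γ-carbon C4 is secured by irreversible deprotonation at −78 °C with the hindered amide base and by keeping the mixture cold so that the small surplus of free ketone cannot equilibrate the enolate, while C-acylation over O-acylation follows from the amide electrophile and its lithium chelate. The (R)-carbinol centre is retained because no free LiN(iPr)2 is left (4 is in slight excess over the base), the enolate is too weak a base to deprotonate the α-silyloxy amide, and in 10 and 11 the only acidic site is C6. The surplus of enolate also covers an early collapse of 10, since the released β-diketone is then simply deprotonated at C6 and protected as its enolate.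

**Step 7**
Reactants: 11 3-(allyloxy)-6-{(2R)-2-(tert-butyldimethylsilyloxy)-3-[3,4-bis(tert-butyldimethylsilyloxy)phenyl]propanoyl}-2-(3-methylbut-2-en-1-yl)cyclohex-2-en-1-one
Product: 12 (R)-1-[4-(allyloxy)-2-hydroxy-3-(3-methylbut-2-en-1-yl)phenyl]-2-(tert-butyldimethylsilyloxy)-3-[3,4-bis(tert-butyldimethylsilyloxy)phenyl]propan-1-one
Conditions: DDQ (1.05 equiv), 1,4-dioxane, rt
Reagents that add atoms: none
Why: DDQ dehydrogenation, in which the enol form of 11 is a 1-hydroxycyclohexa-1,3-diene so that hydride abstraction from C5 and loss of the C4 proton should give the arene at room temperature, with close to one equivalent of oxidant to limit further oxidation at the prenyl group of the new ortho-prenylphenol.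

**Step 8**
Reactants: 12 (R)-1-[4-(allyloxy)-2-hydroxy-3-(3-methylbut-2-en-1-yl)phenyl]-2-(tert-butyldimethylsilyloxy)-3-[3,4-bis(tert-butyldimethylsilyloxy)phenyl]propan-1-one
Product: 13 (R)-2-(tert-butyldimethylsilyloxy)-3-[3,4-bis(tert-butyldimethylsilyloxy)phenyl]-1-[2,4-dihydroxy-3-(3-methylbut-2-en-1-yl)phenyl]propan-1-one
Conditions: Pd(PPh3)4 (5 mol %), morpholine (5 equiv), THF, rt
Reagents that add atoms: none
Why: Tsuji–Trost deallylation, in which zerovalent palladium ionises the aryl allyl ether to a π-allylpalladium phenoxide and morpholine takes up the allyl group, leaves the unactivated prenyl alkene, the silyl ethers and the ketone alone.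

**Step 9**
Reactants: 13 (R)-2-(tert-butyldimethylsilyloxy)-3-[3,4-bis(tert-butyldimethylsilyloxy)phenyl]-1-[2,4-dihydroxy-3-(3-methylbut-2-en-1-yl)phenyl]propan-1-one
Product: 14 (R)-1-[2,4-dihydroxy-3-(3-methylbut-2-en-1-yl)phenyl]-3-(3,4-dihydroxyphenyl)-2-hydroxypropan-1-one
Conditions: Et3N·3HF (excess), THF/MeCN, rt to 40 °C, Ar
Reagents that add atoms: none
Why: Fluoride-mediated desilylation of the two aryl and the one secondary alkyl silyl ether with a buffered, non-basic fluoride source, so that the α-hydroxy ketone is not enolised and the stereocentre taken from the chiral pool is kept.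

**Compound list**
1 | cyclohexane-1,3-dione | O=C1CCCC(=O)C1 | starting material
2 | prenyl bromide (1-bromo-3-methylbut-2-ene) | CC(C)=CCBr | starting material
3 | 2-(3-methylbut-2-en-1-yl)cyclohexane-1,3-dione | CC(C)=CCC1C(=O)CCCC1=O | intermediate
4 | 3-(allyloxy)-2-(3-methylbut-2-en-1-yl)cyclohex-2-en-1-one | C=CCOC1=C(CC=C(C)C)C(=O)CCC1 | intermediate
5 | (R)-danshensu, (R)-3-(3,4-dihydroxyphenyl)-2-hydroxypropanoic acid | OC(=O)[C@H](O)Cc1ccc(O)c(O)c1 | starting material
6 | methyl (R)-3-(3,4-dihydroxyphenyl)-2-hydroxypropanoate | COC(=O)[C@H](O)Cc1ccc(O)c(O)c1 | intermediate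
7 | methyl (R)-2-(tert-butyldimethylsilyloxy)-3-[3,4-bis(tert-butyldimethylsilyloxy)phenyl]propanoate | COC(=O)[C@H](O[Si](C)(C)C(C)(C)C)Cc1ccc(O[Si](C)(C)C(C)(C)C)c(O[Si](C)(C)C(C)(C)C)c1 | intermediate
8 | (R)-2-(tert-butyldimethylsilyloxy)-3-[3,4-bis(tert-butyldimethylsilyloxy)phenyl]-N-methoxy-N-methylpropanamide | CON(C)C(=O)[C@H](O[Si](C)(C)C(C)(C)C)Cc1ccc(O[Si](C)(C)C(C)(C)C)c(O[Si](C)(C)C(C)(C)C)c1 | intermediate
9 | lithium 5-(allyloxy)-6-(3-methylbut-2-en-1-yl)cyclohexa-1,5-dien-1-olate (C6 lithium enolate of 4, not isolated) | C=CCOC1=C(CC=C(C)C)C(O[Li])=CCC1 | intermediate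
10 | lithium (2R)-1-[4-(allyloxy)-3-(3-methylbut-2-en-1-yl)-2-oxocyclohex-3-en-1-yl]-2-(tert-butyldimethylsilyloxy)-3-[3,4-bis(tert-butyldimethylsilyloxy)phenyl]-1-[methoxy(methyl)amino]propan-1-olate (chelated tetrahedral adduct, not isolated; ring C1 and hemiaminal carbon unspecified) | C=CCOC1=C(CC=C(C)C)C(=O)C(CC1)C(O[Li])(N(C)OC)[C@H](O[Si](C)(C)C(C)(C)C)Cc1ccc(O[Si](C)(C)C(C)(C)C)c(O[Si](C)(C)C(C)(C)C)c1 | intermediate
11 | 3-(allyloxy)-6-{(2R)-2-(tert-butyldimethylsilyloxy)-3-[3,4-bis(tert-butyldimethylsilyloxy)phenyl]propanoyl}-2-(3-methylbut-2-en-1-yl)cyclohex-2-en-1-one (C6 unspecified, largely enolised) | C=CCOC1=C(CC=C(C)C)C(=O)C(CC1)C(=O)[C@H](O[Si](C)(C)C(C)(C)C)Cc1ccc(O[Si](C)(C)C(C)(C)C)c(O[Si](C)(C)C(C)(C)C)c1 | intermediate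
12 | (R)-1-[4-(allyloxy)-2-hydroxy-3-(3-methylbut-2-en-1-yl)phenyl]-2-(tert-butyldimethylsilyloxy)-3-[3,4-bis(tert-butyldimethylsilyloxy)phenyl]propan-1-one | C=CCOc1ccc(C(=O)[C@H](O[Si](C)(C)C(C)(C)C)Cc2ccc(O[Si](C)(C)C(C)(C)C)c(O[Si](C)(C)C(C)(C)C)c2)c(O)c1CC=C(C)C | intermediate
13 | (R)-2-(tert-butyldimethylsilyloxy)-3-[3,4-bis(tert-butyldimethylsilyloxy)phenyl]-1-[2,4-dihydroxy-3-(3-methylbut-2-en-1-yl)phenyl]propan-1-one | CC(C)=CCc1c(O)ccc(C(=O)[C@H](O[Si](C)(C)C(C)(C)C)Cc2ccc(O[Si](C)(C)C(C)(C)C)c(O[Si](C)(C)C(C)(C)C)c2)c1O | intermediate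
14 | (R)-1-[2,4-dihydroxy-3-(3-methylbut-2-en-1-yl)phenyl]-3-(3,4-dihydroxyphenyl)-2-hydroxypropan-1-one (CNP0408242.1) | CC(C)=CCc1c(O)ccc(C(=O)[C@H](O)Cc2ccc(O)c(O)c2)c1O | target

**Totals.** Total step count: 9. Longest linear sequence: 7 steps (5 to 14 through steps 3 to 9); steps 1 and 2 form the two-step branch that joins at step 6.

**Steps most likely to fail**

Step 6. The stabilised, hindered enolate may add too slowly to the α-silyloxy amide, so that on warming the kinetic enolate equilibrates to the γ-dienolate or the adduct reverts to its components. The fallback replaces acylation by aldol addition and oxidation. It sets out from 8, which is reduced with iBu2AlH in THF at −78 °C to the aldehyde (R)-2-(tert-butyldimethylsilyloxy)-3-[3,4-bis(tert-butyldimethylsilyloxy)phenyl]propanal F1. Enolate 9, made from 4 as in step 6, is added to F1 at −78 °C, where carbonyl addition should outrun enolisation of the aldehyde. This should give the aldol 3-(allyloxy)-6-{(2R)-2-(tert-butyldimethylsilyloxy)-3-[3,4-bis(tert-butyldimethylsilyloxy)phenyl]-1-hydroxypropyl}-2-(3-methylbut-2-en-1-yl)cyclohex-2-en-1-one F2 as a diastereomer mixture of no consequence. Oxidation of F2 with Dess–Martin periodinane and NaHCO3 in CH2Cl2 should then give the β-diketone, and the route is rejoined at 11.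

Step 7. Over-oxidation may occur: once the arene has formed, DDQ can abstract hydride from the prenyl CH2 of the ortho-prenylphenol (oxidative cyclisation towards a chromene) or from the benzylic CH2 next to the silylated catechol. The fallback replaces hydride abstraction by selenoxide elimination. It sets out from 11, which is deprotonated with NaH in THF and selenenylated with PhSeCl at −78 °C; the enolate should react far faster than the trisubstituted alkene. This should give 3-(allyloxy)-6-{(2R)-2-(tert-butyldimethylsilyloxy)-3-[3,4-bis(tert-butyldimethylsilyloxy)phenyl]propanoyl}-2-(3-methylbut-2-en-1-yl)-6-(phenylselanyl)cyclohex-2-en-1-one F3. Oxidation with H2O2 and pyridine in CH2Cl2 at 0 °C should give the selenoxide 3-(allyloxy)-6-{(2R)-2-(tert-butyldimethylsilyloxy)-3-[3,4-bis(tert-butyldimethylsilyloxy)phenyl]propanoyl}-2-(3-methylbut-2-en-1-yl)-6-(phenylseleninyl)cyclohex-2-en-1-one F4. Syn-elimination across C5–C6 then gives a cross-conjugated dienone that tautomerises to the phenol, and the route is rejoined at 12.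

Step 9. Cleavage of the hindered secondary silyl ether next to the ketone may stall, and forcing it may cause enolisation at the carbinol carbon (loss of configuration or ketol isomerisation) and air oxidation of the free catechol. The fallback is a staged deprotection that ends with acid solvolysis. It sets out from 13. KHF2 in MeOH at rt should cleave only the two aryl silyl ethers and give (R)-2-(tert-butyldimethylsilyloxy)-1-[2,4-dihydroxy-3-(3-methylbut-2-en-1-yl)phenyl]-3-(3,4-dihydroxyphenyl)propan-1-one F5. The remaining alkyl silyl ether is then removed by acid methanolysis (dilute HCl in MeOH, 0 °C to rt, argon), mild enough to spare the prenyl group, and the route is rejoined at 14.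

**Further compounds**
F1 | step 6 | (R)-2-(tert-butyldimethylsilyloxy)-3-[3,4-bis(tert-butyldimethylsilyloxy)phenyl]propanal | O=C[C@H](O[Si](C)(C)C(C)(C)C)Cc1ccc(O[Si](C)(C)C(C)(C)C)c(O[Si](C)(C)C(C)(C)C)c1
F2 | step 6 | 3-(allyloxy)-6-{(2R)-2-(tert-butyldimethylsilyloxy)-3-[3,4-bis(tert-butyldimethylsilyloxy)phenyl]-1-hydroxypropyl}-2-(3-methylbut-2-en-1-yl)cyclohex-2-en-1-one | C=CCOC1=C(CC=C(C)C)C(=O)C(CC1)C(O)[C@H](O[Si](C)(C)C(C)(C)C)Cc1ccc(O[Si](C)(C)C(C)(C)C)c(O[Si](C)(C)C(C)(C)C)c1
F3 | step 7 | 3-(allyloxy)-6-{(2R)-2-(tert-butyldimethylsilyloxy)-3-[3,4-bis(tert-butyldimethylsilyloxy)phenyl]propanoyl}-2-(3-methylbut-2-en-1-yl)-6-(phenylselanyl)cyclohex-2-en-1-one | C=CCOC1=C(CC=C(C)C)C(=O)C(CC1)([Se]c1ccccc1)C(=O)[C@H](O[Si](C)(C)C(C)(C)C)Cc1ccc(O[Si](C)(C)C(C)(C)C)c(O[Si](C)(C)C(C)(C)C)c1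
F4 | step 7 | 3-(allyloxy)-6-{(2R)-2-(tert-butyldimethylsilyloxy)-3-[3,4-bis(tert-butyldimethylsilyloxy)phenyl]propanoyl}-2-(3-methylbut-2-en-1-yl)-6-(phenylseleninyl)cyclohex-2-en-1-one | C=CCOC1=C(CC=C(C)C)C(=O)C(CC1)([Se](=O)c1ccccc1)C(=O)[C@H](O[Si](C)(C)C(C)(C)C)Cc1ccc(O[Si](C)(C)C(C)(C)C)c(O[Si](C)(C)C(C)(C)C)c1
F5 | step 9 | (R)-2-(tert-butyldimethylsilyloxy)-1-[2,4-dihydroxy-3-(3-methylbut-2-en-1-yl)phenyl]-3-(3,4-dihydroxyphenyl)propan-1-one | CC(C)=CCc1c(O)ccc(C(=O)[C@H](O[Si](C)(C)C(C)(C)C)Cc2ccc(O)c(O)c2)c1O
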